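If the first end groups are followed entry by entry through the books, the flask below closes on two quantities read from the earlier runs, the link quotient and the isomer entry.

| flask | first end groups | second end groups | one-sided end groups | remark | time |
|---|---|---|---|---|---|
| violet | 20 mM | 20 mM (fed, over 30 min) | 1.4 mM | run made earlier |  |
| red | 20 mM | 20 mM (fed, over 30 min) | 2.2 mM | run made earlier |  |
| grey | 30 mM | 20 mM (fed, over 30 min) | 1 mM | run made earlier |  |
| flask | 20 mM | 20.0 mM (fed, over 30 min) | 1.00 mM |  | 2.5 h |

| run | time / min | first end groups / % | links / % |
|---|---|---|---|
| violet | 20.0 | 40 | 50 |
| violet | 40.0 | 11 | 77 |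
| violet | 50.0 | 12 | 78 |
| violet | 80.0 | 14 | 74 |
| violet | 90.0 | 14 | 74 |
| red | 8.00 | 68 | 22 |
| red | 15.0 | 48 | 39 |
| red | 25.0 | 25 | 63 |
| red | 50.0 | 10 | 75 |
| red | 90.0 | 11 | 75 |
| grey | 8.00 | 84 | 16 |
| grey | 25.0 | 46 | 51 |
| grey | 40.0 | 35 | 62 |
| grey | 60.0 | 32 | 60 |
| grey | 90.0 | 33 | 58 |

(each reading ± 1.5 percentage points)

- the numbers in the tables scatter by 1.5 percentage points (one standard deviation)
- the reaction counts as stopped when no species that holds the first end groups changes by six tenths of a point or more over the second half of the time

* why nothing more happens at 2.5 h, or that something still does (the second end groups has run out first / forward and back rates have come level / all of the first end groups has reacted / it is still moving)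
* conversion of first end groups at 2.5 h
* amount of links at 2.5 h, in percent of the first end groups charged
* amount of isomer of the product at 2.5 h, in percent of the first end groups charged
* amount of capped ends at 2.5 h, in percent of the first end groups charged
* amount of links if the flask were left three thousand times as long, in percent of the first end groups charged

First end groups are the limiting reagent, because the flask charges 20 mM of them against 21.0 mM of second and one-sided end groups together. Each first end group that reacts takes one partner with it, and links and their isomer keep theirs. Once the one-sided end groups are used up and the feed is in, free second end groups B minus free first end groups A is therefore a fixed D, the second and one-sided charges minus the first charge.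

The red run gives the constant. At 90.0 min, with L for links:

A = 2.20 mM, B = A + D = 4.40 mM, L = 15.0 mM

K = L/(A·B) = 1.55 mM⁻¹

This K is the link quotient, links per product of the free end groups. It is a reading and carries the scatter of the table.

The ledger for the flask, as reckoned here, has these entries.

Capped ends: 5.00%, the one-sided charge. The red run supports this entry, falling short by 10 percentage points at 8.00 min against a charge of 11.0%.

Isomer: the violet run leaves 5.00% unbooked at 90.0 min, and scaled with time this becomes 8.33%.

Links and free first end groups share the rest, S = 17.3 mM, with D = 1.00 mM:

K·A·(A + D) = S − A, so A = 2.62 mM

This closes the books at conversion 86.9% and links 73.6%.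

The forecast, on the grounds of “a reversible link step, with K ≈ 1.5 mM⁻¹ from the late values, slowly drained by isomerisation”, says it is still moving, with conversion 86.5% (83% to 90%), links 74% (69% to 79%), isomer 7% (4% to 11%), capped ends 5% (4% to 6%) and, for the far later time asked, links 10% (0% to 60%). Its isomer stands a little below the entry reckoned here.

In the flask, it is still moving, with conversion 87.5%, links 69.8%, isomer 12.7%, capped ends 5.00% and, for the far later time asked, links 32.3%.

first end groups + second end groups ⇌ links (K = 1600 L mol⁻¹, k = 0.620 L mol⁻¹ s⁻¹); links ⇌ isomer of the product (K = 1.70, k = 2.20 × 10⁻⁵ s⁻¹); first end groups + one-sided end groups → capped ends (k = 21.0 L mol⁻¹ s⁻¹) At 2.50 h first end groups have a forward half-life of 0.089 h in the link step, shorter than the time. Links have a forward half-life of 8.8 h towards isomer, longer than the time. K on the simulated links of this flask gives first end groups of 2.54 mM, or 12.7%, and the flask holds 13%. In the neighbour fed 12 mM of second end groups, D is −7.00 mM, and its links give 38.9% against a simulated 39%.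

Readings and results are calculated with made-up constants, noise included.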